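**Plan**
1. Cuts: first the nine O-benzyl bonds. Then O1–C2 and C4–C4a of ring C in the upper (mesquitol-type) unit are cut together, which frees ring A as 2,3-dibenzyloxyphenol and leaves a C2–C3 trans-oxirane beside a C4 carbinol. Last, C4–C8(D) is cut, back to an epoxy aldehyde and 8-metalated catechin.
2. Enabling feature: C4 sits on C8 of ring D, flanked by O7 and the ring-F oxygen with O5 para, so its hydroxyl ionises under very mild acid. The ring-A carbon that becomes C4a is ortho to O1, para to O7, and the only unsubstituted ortho site, because C8 carries oxygen.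
3. Forward order: rings D, F and E come intact from (+)-catechin, and ring B from 3,4-dibenzyloxybenzaldehyde. The C2–C3–C4 chain is grown on ring B, epoxidised and joined to C8(D). Ring A is then brought in and ring C closed around it in one flask, and hydrogenolysis ends the route.
4. Stereochemistry: lower C2/C3 come from the chiral pool. Upper C3 (retained) and C2 (inverted once) come from one organocatalytic epoxidation, and any enantiomeric leakage there becomes a separable diastereomer once catechin is attached. Upper C4 comes from allylic strain in the D-ring-stabilised cation together with the short C2–O1 tether.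

Key step: step 9

Assumption: the sense of induction in step 5 follows the accepted shielding model of diarylprolinol silyl ether iminium ions (S catalyst: Si-face attack at Cβ of cinnamaldehydes), so the R catalyst is chosen.
Assumption: 3,4-dibenzyloxybenzaldehyde, the formyl ylide and both catalyst enantiomers are taken as catalogue items.
Flavan numbering (upper unit rings A, C, B; catechin unit rings D, F, E) is used for the C3 chain throughout.

Step 1
Reactants: 1 (+)-catechin
Product: 2 5,7,3',4'-tetra-O-benzyl-(+)-catechin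
Conditions: BnBr (4.4 equiv), K2CO3, DMF, N2, 0 °C → rt
Reagents that add atoms: benzyl bromide, BrCc1ccccc1
Why: Williamson etherification in which carbonate deprotonates only the four phenols, so the secondary 3-OH stays free and C2/C3 are untouched.

Step 2
Reactants: 2 5,7,3',4'-tetra-O-benzyl-(+)-catechin
Product: 3 8-bromo-5,7,3',4'-tetra-O-benzyl-(+)-catechin
Conditions: NBS (1.0 equiv), CH2Cl2, −45 °C → rt
Reagents that add atoms: N-bromosuccinimide, O=C1CCC(=O)N1Br
Why: Electrophilic aromatic bromination, for which one equivalent of NBS at low temperature is known to take C8 of the phloroglucinol-type ring of benzylated flavan-3-ols in preference to C6 and to leave the catechol ring alone.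

Step 3
Reactants: 3 8-bromo-5,7,3',4'-tetra-O-benzyl-(+)-catechin
Product: 4 8-bromo-3,5,7,3',4'-penta-O-benzyl-(+)-catechin
Conditions: NaH, BnBr, DMF, 0 °C → rt
Reagents that add atoms: benzyl bromide, BrCc1ccccc1
Why: Williamson etherification of the sodium alkoxide removes the only acidic proton before the halogen–lithium exchange, using a group that falls in the final hydrogenolysis.

Step 4
Reactants: 5 3,4-bis(benzyloxy)benzaldehyde
Product: 6 (E)-3-[3,4-bis(benzyloxy)phenyl]prop-2-enal
Conditions: Ph3P=CHCHO (1.1 equiv), toluene, 90 °C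
Reagents that add atoms: (triphenylphosphoranylidene)acetaldehyde, O=CC=P(c1ccccc1)(c1ccccc1)c1ccccc1
Why: Wittig olefination with the stabilised formylmethylene ylide should give the E-enal in a single two-carbon homologation.

Step 5
Reactants: 6 (E)-3-[3,4-bis(benzyloxy)phenyl]prop-2-enal
Product: 7 (2R,3S)-3-[3,4-bis(benzyloxy)phenyl]oxirane-2-carbaldehyde
Conditions: (R)-2-{bis[3,5-bis(trifluoromethyl)phenyl](trimethylsilyloxy)methyl}pyrrolidine (10 mol %), 35% aq. H2O2 (1.3 equiv), CH2Cl2, rt
Reagents that add atoms: hydrogen peroxide, OO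
Why: Jørgensen iminium–enamine epoxidation, in which hydroperoxide adds to the Cβ Re face left open by the bulky group of the R catalyst and the resulting enamine closes on the O–O bond, setting both oxirane carbons (trans, 2R,3S) while the formyl group tempers the benzylic C–O bond.

Step 6
Reactants: 8 2,3-dihydroxybenzaldehyde
Product: 9 2,3-bis(benzyloxy)benzaldehyde
Conditions: BnBr (2.2 equiv), K2CO3, DMF, rt → 50 °C
Reagents that add atoms: benzyl bromide, BrCc1ccccc1
Why: Williamson etherification of both phenols, the chelated 2-OH included once it is deprotonated by carbonate.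

Step 7
Reactants: 9 2,3-bis(benzyloxy)benzaldehyde
Product: 11 2,3-bis(benzyloxy)phenol, via aryl formate 10 (not isolated)
Conditions: mCPBA, CH2Cl2, 0 °C → rt, NaHCO3 wash; crude, K2CO3 (cat.), MeOH, rt
Reagents that add atoms: mCPBA, O=C(OO)c1cccc(Cl)c1
Why: Baeyer–Villiger (Dakin-type) oxidation, in which the electron-rich aryl group migrates in the Criegee adduct to give the formate, and base-catalysed methanolysis then releases the phenol.

Step 8
Reactants: 4 8-bromo-3,5,7,3',4'-penta-O-benzyl-(+)-catechin; 7 (2R,3S)-3-[3,4-bis(benzyloxy)phenyl]oxirane-2-carbaldehyde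
Product: 13 trans-epoxy carbinol (both C4 epimers), via 8-lithio species 12 (not isolated)
Conditions: n-BuLi (1.05 equiv), THF, −78 °C; 7, THF, −78 °C; H2O quench; Et3N-deactivated silica
Reagents that add atoms: none
Why: Bromine–lithium exchange, known for 8-bromo benzylated flavan-3-ols, outruns benzylic metalation at −78 °C, and the aryllithium adds 1,2 to the aldehyde faster than it opens the oxirane; the new carbinol centre needs no control because step 9 ionises it.

Step 9
Reactants: 13 trans-epoxy carbinol (both C4 epimers); 11 2,3-bis(benzyloxy)phenol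
Product: 16 nona-O-benzyl mesquitol-(4α→8)-catechin (upper 3-OH free), via aryloxy diol 14 (not isolated), via C4 cation 15 (not isolated)
Conditions: 11 (1.2 equiv), Ti(OiPr)4 (1.1 equiv), 4 Å MS, CH2Cl2, −20 → 0 °C; dilute to ca. 5 mM, TiCl4 (1.1 equiv), −78 → −40 °C; aq. NaHCO3
Reagents that add atoms: none
Why: Proposed new method: Ti(OiPr)4 exchanges ligands with the C4 hydroxyl of 13 and with phenol 11, the metal bridges O4 and the oxirane oxygen, and the aryloxide oxygen attacks the distal, B-ring-benzylic C2 from the rear, so that C2 goes from S to R by inversion, the C3–O bond is never broken, and the anti aryloxy diol 14 results, which maps onto a 2,3-trans flavan. TiCl4 then comproportionates with the alkoxides to TiCl2(OiPr)2, acidic enough to ionise the C4–O bond of either epimer to the single cation 15, which is delocalised onto O5, O7 and the ring-F oxygen of ring D, whereas C2–O1 has only one para oxygen behind it and should hold at low temperature. C4a adds to C4 and loses its proton, an intramolecular Friedel–Crafts alkylation that closes the six-membered ring C in the 6-exo-trig mode with respect to the quinoid C4=C8(D) bond. The closest known reactions are the titanium-isopropoxide-mediated C3-selective opening of 2,3-epoxy alcohols by heteroatom nucleophiles, the invertive opening of aryl glycidols by phenoxides at the benzylic carbon, the acid-induced cyclisation of 3-aryloxy-1-arylpropan-1-ols to 4-arylchromans and the TiCl4-promoted C4–C8 coupling of benzylated flavan-3-ols, and what is new is their relay on one titanium charge in one flask as a [3+3] annulation. C4 is controlled by allylic 1,3-strain: to stay coplanar with a D ring oxygenated on both ortho carbons the cation turns H3 into its plane, which places the titanium-bearing O3 on one face and C2 with its O1-aryl tether on the other, and C4a can reach only the tether face, so that ring D, O3 and ring B all end up equatorial (3,4-trans, 4S). The step needs O- before C-alkylation and C2 before C3 attack (secured by chelation, benzylic activation and the absence of strong acid in the first stage) and ring closure before intermolecular capture (secured by the six-membered transition state, high dilution, near-stoichiometric 11 and the fact that C4a is the only ring-A carbon within reach).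

Step 10
Reactants: 16 nona-O-benzyl mesquitol-(4α→8)-catechin
Product: 17 mesquitol-(4α→8)-catechin (CNP0231186.1)
Conditions: H2 (1 atm), 20% Pd(OH)2/C, THF–MeOH–H2O, rt
Reagents that add atoms: none
Why: Catalytic hydrogenolysis over Pearlman's catalyst, the standard end game for benzylated proanthocyanidins, should cleave the nine O-benzyl bonds while the cyclic C2–O1 ethers and the C4–C8 bond stay intact, so no stereocentre is touched.

**Compound list**
1 | (+)-catechin, (2R,3S) | Oc1cc(O)c2c(c1)O[C@H](c1ccc(O)c(O)c1)[C@@H](O)C2 | starting material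
2 | 5,7,3',4'-tetra-O-benzyl-(+)-catechin, (2R,3S), 3-OH free | O(Cc5ccccc5)c1cc(OCc5ccccc5)c2c(c1)O[C@H](c1ccc(OCc5ccccc5)c(OCc5ccccc5)c1)[C@@H](O)C2 | intermediate
3 | 8-bromo-5,7,3',4'-tetra-O-benzyl-(+)-catechin, (2R,3S) | Brc3c(OCc5ccccc5)cc(OCc5ccccc5)c4c3O[C@H](c3ccc(OCc5ccccc5)c(OCc5ccccc5)c3)[C@@H](O)C4 | intermediate
4 | 8-bromo-3,5,7,3',4'-penta-O-benzyl-(+)-catechin, (2R,3S) | Brc3c(OCc5ccccc5)cc(OCc5ccccc5)c4c3O[C@H](c3ccc(OCc5ccccc5)c(OCc5ccccc5)c3)[C@@H](OCc5ccccc5)C4 | intermediate
5 | 3,4-bis(benzyloxy)benzaldehyde | O=Cc1ccc(OCc2ccccc2)c(OCc2ccccc2)c1 | starting material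
6 | (E)-3-[3,4-bis(benzyloxy)phenyl]prop-2-enal | O=C/C=C/c1ccc(OCc2ccccc2)c(OCc2ccccc2)c1 | intermediate
7 | (2R,3S)-3-[3,4-bis(benzyloxy)phenyl]oxirane-2-carbaldehyde (trans) | O(Cc5ccccc5)c1ccc([C@@H]6O[C@H]6C=O)cc1OCc5ccccc5 | intermediate
8 | 2,3-dihydroxybenzaldehyde | O=Cc1cccc(O)c1O | starting material
9 | 2,3-bis(benzyloxy)benzaldehyde | O=Cc1cccc(OCc2ccccc2)c1OCc2ccccc2 | intermediate
10 | 2,3-bis(benzyloxy)phenyl formate (not isolated) | O=COc1cccc(OCc2ccccc2)c1OCc2ccccc2 | intermediate
11 | 2,3-bis(benzyloxy)phenol | Oc1cccc(OCc2ccccc2)c1OCc2ccccc2 | intermediate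
12 | 8-lithio-3,5,7,3',4'-penta-O-benzyl-(+)-catechin (not isolated) | [Li]c3c(OCc5ccccc5)cc(OCc5ccccc5)c4c3O[C@H](c3ccc(OCc5ccccc5)c(OCc5ccccc5)c3)[C@@H](OCc5ccccc5)C4 | intermediate
13 | [(2S,3S)-3-(3,4-dibenzyloxyphenyl)oxiran-2-yl][(2R,3S)-3,5,7-tribenzyloxy-2-(3,4-dibenzyloxyphenyl)chroman-8-yl]methanol, both carbinol (C4) epimers | O(Cc5ccccc5)c1ccc([C@@H]6O[C@H]6C(O)c3c(OCc5ccccc5)cc(OCc5ccccc5)c4c3O[C@H](c3ccc(OCc5ccccc5)c(OCc5ccccc5)c3)[C@@H](OCc5ccccc5)C4)cc1OCc5ccccc5 | intermediate
14 | (2S,3R)-3-(3,4-dibenzyloxyphenyl)-3-(2,3-dibenzyloxyphenoxy)-1-(penta-O-benzylcatechin-8-yl)propane-1,2-diol, both C1 epimers (flavan C2 R, C3 S), present as its titanium diolate (not isolated) | O(Cc5ccccc5)c1ccc([C@@H](Oc2cccc(OCc5ccccc5)c2OCc5ccccc5)[C@@H](O)C(O)c3c(OCc5ccccc5)cc(OCc5ccccc5)c4c3O[C@H](c3ccc(OCc5ccccc5)c(OCc5ccccc5)c3)[C@@H](OCc5ccccc5)C4)cc1OCc5ccccc5 | intermediate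
15 | C4 benzylic (quinoid) cation derived from 14 by loss of the C4 oxygen (not isolated) | O(Cc5ccccc5)c1ccc([C@@H](Oc2cccc(OCc5ccccc5)c2OCc5ccccc5)[C@@H](O)[CH+]c3c(OCc5ccccc5)cc(OCc5ccccc5)c4c3O[C@H](c3ccc(OCc5ccccc5)c(OCc5ccccc5)c3)[C@@H](OCc5ccccc5)C4)cc1OCc5ccccc5 | intermediate
16 | nona-O-benzyl mesquitol-(4α→8)-catechin: upper unit (2R,3S,4S) with 7,8,3',4'-OBn and free 3-OH, bonded from C4 to C8 of (2R,3S)-penta-O-benzylcatechin | O(Cc5ccccc5)c1ccc([C@H]2Oc3c(ccc(OCc5ccccc5)c3OCc5ccccc5)[C@@H](c3c(OCc5ccccc5)cc(OCc5ccccc5)c4c3O[C@H](c3ccc(OCc5ccccc5)c(OCc5ccccc5)c3)[C@@H](OCc5ccccc5)C4)[C@@H]2O)cc1OCc5ccccc5 | intermediate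
17 | mesquitol-(4α→8)-catechin, (2R,3S,4S)-2-(3,4-dihydroxyphenyl)-4-[(2R,3S)-2-(3,4-dihydroxyphenyl)-3,5,7-trihydroxychroman-8-yl]chroman-3,7,8-triol | Oc1ccc([C@H]2Oc3c(ccc(O)c3O)[C@@H](c3c(O)cc(O)c4c3O[C@H](c3ccc(O)c(O)c3)[C@@H](O)C4)[C@@H]2O)cc1O | target

Total step count: 10.
Longest linear sequence: 6 steps (1 → 2 → 3 → 4 → 13 → 16 → 17).

**Steps most likely to fail**

Step 9.
- What may go wrong in the first stage: the donor-substituted benzylic oxirane may open in an SN1-like way with loss of inversion at C2. The phenol may attack through carbon instead of oxygen, or an isopropoxide ligand may be transferred.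
- What may go wrong after TiCl4 is added: C2–O1 may ionise alongside C4–O, a hydride may shift from C3, or intermolecular capture may lead to oligomers.
- Fallback (known chemistry only): the two bond formations are separated and the leaving group at C4 is changed. Setting out from 13 and 11, the titanium-isopropoxide-mediated opening is run alone and diol 14 is isolated and freed from any C2 epimer.
- Thiolysis with phenylmethanethiol and acetic acid in CH2Cl2, the standard interception of flavan C4 cations, gives the C4 benzyl thioether F1.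
- Silver tetrafluoroborate in THF at 0 °C, the thiophilic activation known from interflavanyl bond formation, then releases the cation without Lewis or Brønsted acid and closes ring C. This returns to the route at 16.

Step 8.
- What may go wrong: the aryllithium may attack the oxirane, the lithium alkoxide may undergo Payne-type migration, benzylic metalation may compete with the exchange, or the electron-rich epoxy carbinol may open under acid during isolation.
- Fallback: the oxirane is installed after the C4–C8 bond, at the ketone oxidation level. Setting out from 4 (lithiated to 12 as before) and enal 6, 1,2-addition gives the allylic alcohol F2.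
- MnO2 oxidation gives the chalcone-type enone F3.
- Juliá–Colonna epoxidation (poly-L-leucine, urea–H2O2, DBU, THF) gives the (αR,βS)-epoxy ketone F4, which is much less prone to ionisation.
- NaBH4 in THF–MeOH at −20 °C reduces F4 to the carbinol epimers, returning to the route at 13.

Step 5.
- What may go wrong: iminium formation from the donor-substituted enal may be sluggish. That would let uncatalysed peroxide addition or hydrolytic opening of the benzylic oxirane compete and would erode facial selectivity.
- Fallback: reagent control is moved to the allylic alcohol. Setting out from 6, DIBAL-H reduction in CH2Cl2 at −78 °C gives the cinnamyl alcohol F5.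
- Sharpless asymmetric epoxidation (L-(+)-DIPT, Ti(OiPr)4, TBHP, 4 Å MS, −20 °C) gives the (2S,3S)-glycidol F6.
- Parikh–Doering oxidation (SO3·pyridine, DMSO, Et3N) returns to the route at 7.

**Further compounds**
F1 | step 9 | C4 benzyl thioether of 14 (both C4 epimers; flavan C2 and C3 as in 14) | O(Cc5ccccc5)c1ccc([C@@H](Oc2cccc(OCc5ccccc5)c2OCc5ccccc5)[C@@H](O)C(SCc5ccccc5)c3c(OCc5ccccc5)cc(OCc5ccccc5)c4c3O[C@H](c3ccc(OCc5ccccc5)c(OCc5ccccc5)c3)[C@@H](OCc5ccccc5)C4)cc1OCc5ccccc5
F2 | step 8 | (E)-3-(3,4-dibenzyloxyphenyl)-1-(penta-O-benzylcatechin-8-yl)prop-2-en-1-ol, both carbinol epimers | O(Cc5ccccc5)c1ccc(/C=C/C(O)c3c(OCc5ccccc5)cc(OCc5ccccc5)c4c3O[C@H](c3ccc(OCc5ccccc5)c(OCc5ccccc5)c3)[C@@H](OCc5ccccc5)C4)cc1OCc5ccccc5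
F3 | step 8 | (E)-3-(3,4-dibenzyloxyphenyl)-1-(penta-O-benzylcatechin-8-yl)prop-2-en-1-one | O(Cc5ccccc5)c1ccc(/C=C/C(=O)c3c(OCc5ccccc5)cc(OCc5ccccc5)c4c3O[C@H](c3ccc(OCc5ccccc5)c(OCc5ccccc5)c3)[C@@H](OCc5ccccc5)C4)cc1OCc5ccccc5
F4 | step 8 | [(2R,3S)-3-(3,4-dibenzyloxyphenyl)oxiran-2-yl](penta-O-benzylcatechin-8-yl)methanone | O(Cc5ccccc5)c1ccc([C@@H]6O[C@H]6C(=O)c3c(OCc5ccccc5)cc(OCc5ccccc5)c4c3O[C@H](c3ccc(OCc5ccccc5)c(OCc5ccccc5)c3)[C@@H](OCc5ccccc5)C4)cc1OCc5ccccc5
F5 | step 5 | (E)-3-[3,4-bis(benzyloxy)phenyl]prop-2-en-1-ol | OC/C=C/c1ccc(OCc2ccccc2)c(OCc2ccccc2)c1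
F6 | step 5 | [(2S,3S)-3-(3,4-dibenzyloxyphenyl)oxiran-2-yl]methanol | O(Cc5ccccc5)c1ccc([C@@H]6O[C@H]6CO)cc1OCc5ccccc5
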